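## Retrosynthetic overview

- **Feature:** two identical 4-hydroxyphenyl rings end C1 and C7 of a heptane chain whose oxygen-bearing C3 and C5 are both R. The parent 3,5-diol is therefore C2-symmetric, so the aryl–C1 and aryl–C7 bonds are equivalent, and so are the two oxygens towards acetylation.
- **Late stage:** the C3 acetate comes from the C2-symmetric diol through a cyclic orthoacetate (either ring opening gives the same ester); the phenols are carried as benzyl ethers and freed last.
- **Key disconnection:** aryl–C1 and aryl–C7 are formed together by twofold hydroboration and B-alkyl Suzuki–Miyaura coupling of the (4S,6S)-divinyl acetonide with two molecules of 1-(benzyloxy)-4-bromobenzene.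
- **Core:** the divinyl diol comes from (2S,4S)-1,2:4,5-diepoxypentane and a sulfonium ylide; the diepoxide comes from Ru–BINAP hydrogenation of 1,5-dichloropentane-2,4-dione, which sets C3 and C5.
- **Rings:** both benzene rings are bought and no ring of the target is built. Only temporary rings appear: two oxiranes (step 2), the 1,3-dioxane acetonide (step 4, removed in step 6) and the cyclic orthoester (step 7).

Key step: step 5

Assumption: 1,5-dichloropentane-2,4-dione (1) is taken as a catalogue compound. Ru–(R)-BINAP is taken to deliver hydrogen in the same spatial sense as in its reduction of pentane-2,4-dione to the (R,R)-diol; with the chloromethyl groups that sense is named (2S,4S).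

## Route

Step 1
Reactants: 1 1,5-dichloropentane-2,4-dione
Product: 2 (2S,4S)-1,5-dichloropentane-2,4-diol
Conditions: H2 (85 bar), [RuCl2((R)-BINAP)]2·NEt3 (0.2 mol%), MeOH, 90 °C; recrystallisation
Reagents that add atoms: none
Why: Noyori asymmetric hydrogenation of a β-diketone, in which the first C=O is reduced under chelation by the second and the resulting β-hydroxy ketone again under catalyst control, so the (R)-BINAP ligand sets both carbinol centres as the anti (C2) diol, and crystallisation should remove the meso isomer and raise the enantiopurity.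

Step 2
Reactants: 2 (2S,4S)-1,5-dichloropentane-2,4-diol
Product: 3 (2S,2'S)-2,2'-methylenebis(oxirane) [(2S,4S)-1,2:4,5-diepoxypentane]
Conditions: powdered KOH, Et2O, rt; careful distillation
Reagents that add atoms: none
Why: twofold intramolecular Williamson etherification (alkoxide displaces the adjacent primary chloride, 3-exo-tet), in which the C–O bonds at the stereocentres are not broken, so both centres are retained.

Step 3
Reactants: 3 (2S,2'S)-2,2'-methylenebis(oxirane)
Product: 5 (3S,5S)-hepta-1,6-diene-3,5-diol, via bis-sulfonium dialkoxide betaine 4 (not isolated)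
Conditions: Me3S+ I− (6 equiv), n-BuLi (5.8 equiv), THF, −10 °C; add 3, −10 °C → rt; H2O quench
Reagents that add atoms: trimethylsulfonium iodide, C[S+](C)C.[I-]
Why: one-carbon homologation of a terminal epoxide to an allylic alcohol with dimethylsulfonium methylide, in which the ylide opens each oxirane at CH2 by SN2 and excess ylide then induces loss of Me2S from the γ-oxido sulfonium salt to give the vinyl group, so the carbinol carbons are never touched and keep their configuration.

Step 4
Reactants: 5 (3S,5S)-hepta-1,6-diene-3,5-diol
Product: 6 (4S,6S)-4,6-diethenyl-2,2-dimethyl-1,3-dioxane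
Conditions: 2,2-dimethoxypropane (3 equiv), PPTS (5 mol%), CH2Cl2, rt; Et3N quench, careful evaporation (volatile product)
Reagents that add atoms: 2,2-dimethoxypropane, COC(C)(C)OC
Why: acid-catalysed transketalisation of a 1,3-diol to its acetonide, which closes the trans-4,6-disubstituted dioxane without touching either stereocentre and makes the diol inert to borane and aqueous base.

Step 5
Reactants: 6 (4S,6S)-4,6-diethenyl-2,2-dimethyl-1,3-dioxane; 7 1-(benzyloxy)-4-bromobenzene (two molecules per molecule of 6)
Product: 9 (4R,6R)-4,6-bis{2-[4-(benzyloxy)phenyl]ethyl}-2,2-dimethyl-1,3-dioxane, via bis(B-alkyl-9-BBN) adduct 8 (not isolated)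
Conditions: 9-BBN (2.4 equiv), THF, 0 °C → rt; then 7 (2.3 equiv), PdCl2(dppf)·CH2Cl2 (5 mol%), degassed 3 M aq NaOH, THF, 65 °C
Reagents that add atoms: 1-(benzyloxy)-4-bromobenzene (the second molecule of 7 that enters the product), Brc1ccc(OCc2ccccc2)cc1
Why: 9-BBN adds syn and anti-Markovnikov to each vinyl group to give the bis(primary alkyl)borane 8; each of the two molecules of 7 then undergoes oxidative addition to Pd(0), hydroxide-assisted transmetallation of one primary B–C bond to the arylpalladium(II) and reductive elimination, which form the aryl–C1 and aryl–C7 bonds. The closest known reaction type is the hydroboration/B-alkyl Suzuki–Miyaura coupling of terminal alkenes, allylic ethers included, with aryl bromides. No ring is closed and no new stereocentre is formed, and the (4S,6S) to (4R,6R) change of descriptor is only a change in CIP ranking. The step needs terminal regioselectivity in both hydroborations, secured by the bulk of 9-BBN on a monosubstituted alkene; this also avoids a β-alkoxyborane that could eliminate. It needs complete twofold coupling without β-hydride elimination, for which excess 7 and base and the wide bite angle of dppf are chosen. The two C–O stereocentres are remote from the reacting carbons and are held in the base-stable acetonide, so they should pass through unchanged.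

Step 6
Reactants: 9 (4R,6R)-4,6-bis{2-[4-(benzyloxy)phenyl]ethyl}-2,2-dimethyl-1,3-dioxane
Product: 10 (3R,5R)-1,7-bis[4-(benzyloxy)phenyl]heptane-3,5-diol
Conditions: 1 M aq HCl, THF, rt
Reagents that add atoms: none
Why: acid hydrolysis of the acetonide, in which cleavage occurs at the ketal carbon and not at C3–O or C5–O, so configuration is retained and the benzyl aryl ethers are untouched.

Step 7
Reactants: 10 (3R,5R)-1,7-bis[4-(benzyloxy)phenyl]heptane-3,5-diol
Product: 12 (3R,5R)-1,7-bis[4-(benzyloxy)phenyl]-5-hydroxyheptan-3-yl acetate, via cyclic methyl orthoacetate 11 (not isolated)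
Conditions: MeC(OMe)3 (1.5 equiv), PPTS (5 mol%), CH2Cl2, rt; then AcOH/H2O (4:1), rt
Reagents that add atoms: trimethyl orthoacetate, CC(OC)(OC)OC; water, O
Why: monoacylation of a diol through its cyclic orthoester, in which acid-catalysed exchange gives the 2-methoxy-2-methyl-1,3-dioxane and mild aqueous acid opens it through the dioxan-2-ylium ion and hemiorthoester to one hydroxy acetate; the two ring oxygens are related by the C2 axis, so either opening (and any later 1,3-acyl shift) gives the same compound.

Step 8
Reactants: 12 (3R,5R)-1,7-bis[4-(benzyloxy)phenyl]-5-hydroxyheptan-3-yl acetate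
Product: 13 (3R,5R)-5-hydroxy-1,7-bis(4-hydroxyphenyl)heptan-3-yl acetate
Conditions: H2 (1 atm), 10% Pd/C, EtOAc, rt
Reagents that add atoms: none
Why: catalytic hydrogenolysis of the two benzyl aryl ethers, while the non-benzylic secondary acetate and alcohol are inert and the neutral aprotic medium avoids transesterification.

## Compound list

1 | 1,5-dichloropentane-2,4-dione | ClCC(=O)CC(=O)CCl | starting material
2 | (2S,4S)-1,5-dichloropentane-2,4-diol | ClC[C@@H](O)C[C@H](O)CCl | intermediate
3 | (2S,2'S)-2,2'-methylenebis(oxirane) [(2S,4S)-1,2:4,5-diepoxypentane] | C1O[C@H]1C[C@H]1CO1 | intermediate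
4 | (3S,5S)-1,7-bis(dimethylsulfonio)heptane-3,5-diolate (betaine, not isolated) | C[S+](C)CC[C@@H]([O-])C[C@H]([O-])CC[S+](C)C | intermediate
5 | (3S,5S)-hepta-1,6-diene-3,5-diol | C=C[C@@H](O)C[C@H](O)C=C | intermediate
6 | (4S,6S)-4,6-diethenyl-2,2-dimethyl-1,3-dioxane | CC1(C)O[C@H](C=C)C[C@@H](C=C)O1 | intermediate
7 | 1-(benzyloxy)-4-bromobenzene | Brc1ccc(OCc2ccccc2)cc1 | starting material
8 | 9,9'-{[(4R,6R)-2,2-dimethyl-1,3-dioxane-4,6-diyl]di(ethane-2,1-diyl)}bis(9-borabicyclo[3.3.1]nonane) (not isolated) | CC1(C)O[C@H](CCB2C3CCCC2CCC3)C[C@@H](CCB2C3CCCC2CCC3)O1 | intermediate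
9 | (4R,6R)-4,6-bis{2-[4-(benzyloxy)phenyl]ethyl}-2,2-dimethyl-1,3-dioxane | CC1(C)O[C@H](CCc2ccc(OCc3ccccc3)cc2)C[C@@H](CCc2ccc(OCc3ccccc3)cc2)O1 | intermediate
10 | (3R,5R)-1,7-bis[4-(benzyloxy)phenyl]heptane-3,5-diol | O[C@H](CCc1ccc(OCc2ccccc2)cc1)C[C@H](O)CCc1ccc(OCc2ccccc2)cc1 | intermediate
11 | (4R,6R)-4,6-bis{2-[4-(benzyloxy)phenyl]ethyl}-2-methoxy-2-methyl-1,3-dioxane (not isolated) | COC1(C)O[C@H](CCc2ccc(OCc3ccccc3)cc2)C[C@@H](CCc2ccc(OCc3ccccc3)cc2)O1 | intermediate
12 | (3R,5R)-1,7-bis[4-(benzyloxy)phenyl]-5-hydroxyheptan-3-yl acetate | CC(=O)O[C@H](CCc1ccc(OCc2ccccc2)cc1)C[C@H](O)CCc1ccc(OCc2ccccc2)cc1 | intermediate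
13 | (3R,5R)-5-hydroxy-1,7-bis(4-hydroxyphenyl)heptan-3-yl acetate | CC(=O)O[C@H](CCc1ccc(O)cc1)C[C@H](O)CCc1ccc(O)cc1 | target

## Step count and risks

Total step count: 8. Longest linear sequence: 8 steps (1 to 13; 7 enters at step 5).

**Step 5 (key step).** The second coupling may stall, because transmetallation of a hindered B-alkyl-9-BBN to an electron-rich arylpalladium is slow; protodeboronation and β-hydride elimination at the mono-coupled stage would then compete. The fallback sets out from 6, returns at 9, and inverts the polarity of both chain ends. Compound 6 is hydroborated as before (9-BBN, THF) but the bis-borane 8 is oxidised (NaOH, H2O2) to 2,2'-[(4R,6R)-2,2-dimethyl-1,3-dioxane-4,6-diyl]di(ethan-1-ol) F1. Appel iodination (I2, PPh3, imidazole, CH2Cl2) should give (4S,6S)-4,6-bis(2-iodoethyl)-2,2-dimethyl-1,3-dioxane F2. A copper-catalysed Kochi-type coupling (Li2CuCl4 cat., THF/NMP, 0 °C) of both primary iodides with 4-(benzyloxy)phenylmagnesium bromide F3 (at least two equivalents), made from 7 and magnesium in THF, should then give 9.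

**Step 3.** The twofold homologation may run unevenly: one epoxide may stay unreacted or be opened by an alkoxide of another molecule (oligomerisation), and the small water-soluble diol may be lost on aqueous work-up. The fallback sets out from 3 and returns at 10, giving up the divinyl intermediate; it would be used only if 5 cannot be secured. Both oxiranes are opened at CH2 by [4-(benzyloxy)benzyl]magnesium chloride F4 (two equivalents or more) under copper catalysis (CuI 10 mol%, THF, −30 °C; aq NH4Cl). F4 is prepared from commercial 4-(benzyloxy)benzyl chloride and magnesium at low temperature to hold back Wurtz coupling. The SN2 openings at the terminal carbons leave the carbinol centres as they are, so diol 10 should result directly.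

**Step 7.** Ring closure to the six-membered orthoester of the anti-diol may be incomplete, giving open mixed orthoesters or bridged dimers whose hydrolysis returns diol or over-acetylated material. The fallback sets out from 10 and returns at 12. Heating 10 with Bu2SnO (toluene, reflux, Dean–Stark) should give the stannylene acetal (4R,6R)-4,6-bis{2-[4-(benzyloxy)phenyl]ethyl}-2,2-dibutyl-1,3,2-dioxastanninane F5. Acetyl chloride (1.0 equiv, CH2Cl2, 0 °C) followed by aqueous work-up should then give 12. The two Sn–O bonds are symmetry-equivalent, and after the first acylation the remaining chlorostannyl alkoxide is a poor nucleophile, so a second acetylation is held back.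

## Further compounds

F1 | step 5 | 2,2'-[(4R,6R)-2,2-dimethyl-1,3-dioxane-4,6-diyl]di(ethan-1-ol) | CC1(C)O[C@H](CCO)C[C@@H](CCO)O1
F2 | step 5 | (4S,6S)-4,6-bis(2-iodoethyl)-2,2-dimethyl-1,3-dioxane | CC1(C)O[C@H](CCI)C[C@@H](CCI)O1
F3 | step 5 | 4-(benzyloxy)phenylmagnesium bromide | Br[Mg]c1ccc(OCc2ccccc2)cc1
F4 | step 3 | [4-(benzyloxy)benzyl]magnesium chloride | Cl[Mg]Cc1ccc(OCc2ccccc2)cc1
F5 | step 7 | (4R,6R)-4,6-bis{2-[4-(benzyloxy)phenyl]ethyl}-2,2-dibutyl-1,3,2-dioxastanninane | CCCC[Sn]1(CCCC)O[C@H](CCc2ccc(OCc3ccccc3)cc2)C[C@@H](CCc2ccc(OCc3ccccc3)cc2)O1
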